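## Analysis of the target

Compound 20 is a 2,3,4-trisubstituted tetrahydrofuran (ring atoms O1, C2, C3, C4 and the unsubstituted C5H2) of the lariciresinol type. C2 carries a 4-hydroxy-3,5-dimethoxyphenyl (syringyl) group, C3 a CH2O group acylated by (E)-ferulic acid, and C4 a 4-hydroxy-3-methoxybenzyl (guaiacylmethyl) group. The three contiguous stereocentres are (2S,3R,4R): the C2 aryl group is trans to the C3 side chain, the C3 and C4 side chains are cis, and the C2 aryl and C4 benzyl groups are therefore trans across the ring. The C2–O1 bond is a benzylic ether para to a phenol, so it ionises under acid (epimerisation, or Friedel–Crafts closure onto the guaiacyl ring to an aryltetralin) and can be hydrogenolysed; the cinnamate double bond rules out hydrogenation once the ester is in place; and three free phenols compete with the one aliphatic hydroxyl in acylations. The difficulty lies in the 3,4-cis relation next to a 2,3-trans one, in placing two different aryl groups without ambiguity, and in ordering deprotection and esterification at the end. The strategy rests on a mapping of the ring: O1–C5–C4 with the one-carbon branch on C4 is the skeleton of 2-ethenyloxirane 5, and C2–C3 with a carboxyl-level carbon on C3 is the skeleton of the arylidene malonate 4, so the ring results from joining O1 to C2 and C3 to C4. The second ester of the malonate is not wasted: it is the handle through which C3 is later fixed.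

## Retrosynthetic reasoning

The alkyl C–O bond of the ferulate is cut first, which divides 20 into triol 18 and ferulic acid 19. This bond has to be made last, because the cinnamate alkene would not survive the hydrogenolysis that unmasks the phenols. The forward reaction must therefore acylate the only aliphatic hydroxyl of 18 in the presence of three phenols (two in 18, one in 19), which points to activation of the alcohol and not of the acid.

The CH2OH group on C3 of 18 is traced to the carboxyl group of acid 17. The benzylic CH2 of the guaiacylmethyl chain of 17 is then reconnected to a carboxyl oxygen, which leads through the debenzylated lactone 16 to the bicyclic lactone 15. The gain is stereochemical: a γ-lactone fused across C3–C4 of a five-membered ring can only be cis-fused, so the 3,4-cis relation becomes a matter of ring strain and not of selectivity. The forward step has to cleave two benzyl ethers and the benzylic lactone C–O bond while sparing the C2–O1 ether.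

The hydrogen on the ring-fusion carbon of 15 is traced to a methoxycarbonyl group, which gives lactone ester 13. The forward reaction is a Krapcho demethoxycarbonylation through carboxylate 14. The extra ester is accepted because it is what makes the key step possible, and because its removal after lactonisation leaves no choice for the configuration at C3.

In 13 the lactone acyl–O bond and the aryl–carbinol C–C bond are cut, giving aldehyde 8 and the arylmagnesium reagent 11, which comes from bromide 10 and thus from phenol 9. Forward, the alkoxide 12 formed in the addition can reach only the ester on its own face of the ring. The configuration of the new carbinol carbon is irrelevant, since that carbon becomes a CH2 group later.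

Aldehyde 8 is traced to the ethenyl compound 6 by oxidative cleavage of the alkene (through ozonide 7). The ethenyl group thus stands for the benzylic carbon of the C4 side chain.

In 6 the bonds O1–C2 and C3–C4 are cut together, which gives the arylidene malonate 4 and racemic 2-ethenyloxirane 5. The cut is made here because both fragments are then achiral or racemic and almost commercial. The forward reaction has to create C2 and C4 with the trans relation and with absolute control from a chiral catalyst.

Compound 4 is cut at the C=C bond into aldehyde 2 and dimethyl malonate 3 (Knoevenagel condensation), and 2 is the benzyl ether of syringaldehyde 1. Benzyl is chosen for both phenols because it survives every step up to the hydrogenolysis and leaves there together with the lactone C–O bond.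

## Alternatives that were turned down

Alternative 1: The O1–C2 bond is traced back to a cyclopropane bond. The formylcyclopropane A2, which carries the formyl and guaiacylmethyl groups on one carbon, the syringyl group on the second and the silyloxymethyl group on the third, would be treated with Sc(OTf)3. The bond between the syringyl carbon and the formyl-bearing carbon would break heterolytically to a benzylic cation and an enolate, whose oxygen closes on C2 to give the 2,3-dihydrofuran A1 (Cloke–Wilson ring expansion).
- For it: the whole carbon skeleton with both aryl groups is present before the key step; C3 passes through the rearrangement untouched; no benzylic hydrogenolysis is needed. The silyl protection would also allow the ferulate to be attached before a final fluoride deprotection. On this last point it is stronger than the chosen route, which must esterify in the presence of free phenols.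
- Against it: A2 is a fully substituted, enantioenriched cyclopropane with a quaternary carbon, and making it is a multistep stereochemical problem of its own. The intermediate is the very syringyl cation that the guaiacyl ring can trap in a six-membered Friedel–Crafts closure. C2 is set at a free cation by substrate control only. C4 must still be set by hydrogenating the enol ether of A1 from the face that carries the C2 aryl group.
- Comparison: the chosen strategy reaches its cycloaddition precursor in two steps, sets C2 and C4 with a chiral catalyst and fixes C3 by ring fusion instead of by a facial preference.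

Alternative 2: The C2–C3 bond is cut. The α-diazolactone A4 (trans-4-[(syringylmethoxy)methyl]-5-guaiacyl-3-diazo-γ-butyrolactone, benzyl-protected) would be decomposed with Rh2(OAc)4. The carbenoid at C3 would insert into the benzylic, oxygen-activated C–H bond of the syringylmethyl ether (1,5-insertion) and give the cis-fused bicyclic lactone A3.
- For it: A3 is the same lactone as 15 of the chosen route, with the guaiacyl carbon defined and C2 undefined, so the endgame is shared. The insertion site is electronically favoured, the cis fusion fixes C3 against C4, and no Krapcho step is needed. On the C3/C4 relation it is as strong as the chosen route.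
- Against it: C2 is created in the insertion without a reliable control element. The carbenoid can also attack the electron-rich syringyl ring or form an oxonium ylide at the ether oxygen. A4 needs an enantioenriched trans-disubstituted lactone and a two-stage diazo transfer, and the aryl-bearing stereocentre that is built with effort is destroyed in the hydrogenolysis.
- Comparison: the chosen strategy offers a much shorter access to the same lactone and sets C2 in the step that also sets C4.

Alternative 3: The C3–C4 bond is cut. The epoxy cinnamyl ether A6 would be opened by Cp2TiCl (trivalent titanium, from Cp2TiCl2 and Zn) to the C3 radical, which adds 5-exo to the cinnamyl double bond; the benzylic radical is reduced to the CH2Ar group and the alcohol A5 results.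
- For it: it is the shortest of the four plans. CH2OH and CH2Ar come out of the key step at the right oxidation level, no hydrogenolysis or carboxyl reduction follows, and A5 carries silyl ethers, so the primary hydroxyl can be feruloylated directly. In step count and endgame it is stronger than the chosen route.
- Against it: titanium is used in stoichiometric amount. C3 and C4 are both set in one radical cyclisation by substrate control alone, through an early transition state that usually gives useful but not complete 2,3-trans/3,4-cis selectivity. The absolute configuration would come from an epoxidation with kinetic resolution, which discards half of the material. O-alkylation of an epoxy alkoxide invites Payne rearrangement.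
- Comparison: the chosen strategy is about three steps longer, but it sets the absolute configuration by catalysis from a racemic epoxide and sets C3 by an unambiguous ring fusion.

Key step: step 3

Assumption: the (1R,2R) antipode of the ligand in step 3 is taken to deliver the (4R) centre of 6; if it delivers the mirror image, the (1S,2S) ligand is used and nothing else changes.

Remark: the carbinol carbon made in step 6 becomes a CH2 group in step 8, so both of its epimers (6RS) are carried on together.

## Route

Step 1
Reactants: 1 syringaldehyde
Product: 2 4-(benzyloxy)-3,5-dimethoxybenzaldehyde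
Conditions: BnBr, K2CO3, DMF, 60 °C
Reagents that add atoms: benzyl bromide, BrCc1ccccc1
Why: Williamson ether synthesis on the phenoxide; the aldehyde is inert to carbonate and the hindered phenol is alkylated cleanly in DMF.

Step 2
Reactants: 2 4-(benzyloxy)-3,5-dimethoxybenzaldehyde; 3 dimethyl malonate
Product: 4 dimethyl 2-{[4-(benzyloxy)-3,5-dimethoxyphenyl]methylidene}propanedioate
Conditions: piperidine (cat.), AcOH (cat.), toluene, reflux, Dean–Stark trap
Reagents that add atoms: none
Why: Knoevenagel condensation through the iminium ion, driven by removal of water; the malonate is symmetric, so the alkene has no geometric isomers.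

Step 3
Reactants: 4 dimethyl 2-{[4-(benzyloxy)-3,5-dimethoxyphenyl]methylidene}propanedioate; 5 racemic 2-ethenyloxirane
Product: 6 dimethyl (2R,4R)-2-[4-(benzyloxy)-3,5-dimethoxyphenyl]-4-ethenyloxolane-3,3-dicarboxylate
Conditions: Pd2(dba)3·CHCl3 (2.5 mol %), (1R,2R)-N,N'-bis[2-(diphenylphosphanyl)benzoyl]cyclohexane-1,2-diamine (7.5 mol %), 5 (2 equiv), THF, rt to 40 °C
Reagents that add atoms: none
Why: Zerovalent palladium ionises the allylic C–O bond of either enantiomer of 5 and gives an alkoxide tethered to a π-allylpalladium cation; the two diastereomeric complexes interconvert by π–σ–π isomerisation faster than they are trapped, so the racemate is funnelled through the ligand-matched one (dynamic kinetic asymmetric transformation). The alkoxide adds reversibly to the benzylidene carbon of 4 (oxa-Michael addition, O1–C2), and the malonate carbanion so formed attacks the internal allyl terminus on the face opposite to palladium (C3–C4). The closest known reaction type is the palladium-catalysed formal (3+2) cycloaddition of vinyl epoxides with doubly activated alkenes, which has enantioselective versions with chiral phosphines. The tetrahydrofuran closes in a 5-exo mode with respect to the allyl unit and leaves the ethenyl group outside the ring; attack at the far terminus would need a seven-membered ring and is not expected. C4 is controlled by the chiral ligand, which decides the allyl face that is offered to the tethered carbanion. C2 is controlled in the ring closure and not in the oxa-Michael step: because the two epimeric adducts interconvert through the reverse reaction, the one that cyclises faster is drained, and that should be the one with the aryl group pseudo-equatorial and turned away from the palladium-bound allyl fragment, which gives the 2,4-trans isomer. The step needs internal regioselectivity, enantioselectivity at C4 and trans selectivity at C2; the geminal diester makes the carbanion soft enough for the allylic alkylation, and its symmetry removes any question of geometry or of configuration at C3.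

Step 4
Reactants: 6 dimethyl (2R,4R)-2-[4-(benzyloxy)-3,5-dimethoxyphenyl]-4-ethenyloxolane-3,3-dicarboxylate
Product: 8 dimethyl (2R,4R)-2-[4-(benzyloxy)-3,5-dimethoxyphenyl]-4-formyloxolane-3,3-dicarboxylate, via secondary ozonide 7 (not isolated)
Conditions: O3, CH2Cl2, −78 °C (Sudan Red 7B as end-point indicator); then PPh3, −78 °C to rt
Reagents that add atoms: ozone, [O-][O+]=O
Why: Ozonolysis of the monosubstituted alkene gives ozonide 7, which PPh3 reduces to the aldehyde; at −78 °C with ozone dosed to the indicator end point the terminal alkene should react well before the trialkoxyarene or the benzyl ether. C4 is now α to an aldehyde, so the work-up is kept neutral and 8 is used without storage.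

Step 5
Reactants: 9 4-bromo-2-methoxyphenol
Product: 10 1-(benzyloxy)-4-bromo-2-methoxybenzene
Conditions: BnBr, K2CO3, DMF, rt
Reagents that add atoms: benzyl bromide, BrCc1ccccc1
Why: Williamson ether synthesis; the benzyl ether masks the acidic phenol for the Grignard step and leaves in the same hydrogenolysis as the other benzyl group.

Step 6
Reactants: 8 dimethyl (2R,4R)-2-[4-(benzyloxy)-3,5-dimethoxyphenyl]-4-formyloxolane-3,3-dicarboxylate; 10 1-(benzyloxy)-4-bromo-2-methoxybenzene
Product: 13 methyl (1S,2R,5R,6RS)-2-[4-(benzyloxy)-3,5-dimethoxyphenyl]-6-[4-(benzyloxy)-3-methoxyphenyl]-8-oxo-3,7-dioxabicyclo[3.3.0]octane-1-carboxylate, via arylmagnesium bromide 11 (not isolated), via bromomagnesium alkoxide 12 (not isolated)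
Conditions: 10, Mg, THF, reflux; then 8 (1.1 equiv of 11), THF, −78 to 0 °C; aq NH4Cl
Reagents that add atoms: none
Why: Grignard addition to the aldehyde is much faster than to the methyl esters at −78 °C, and the alkoxide 12 then closes a γ-lactone on the ester that lies on its own face of the ring (the other ester cannot reach), expelling methoxide. The new carbinol centre (C6) is formed as a mixture that does not matter; the new quaternary centre C1 is fixed by the cis fusion; any hydroxy diester left after work-up is closed with catalytic PPTS in warm toluene.

Step 7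
Reactants: 13 methyl (1S,2R,5R,6RS)-2-[4-(benzyloxy)-3,5-dimethoxyphenyl]-6-[4-(benzyloxy)-3-methoxyphenyl]-8-oxo-3,7-dioxabicyclo[3.3.0]octane-1-carboxylate
Product: 15 (1S,2S,5R,6RS)-2-[4-(benzyloxy)-3,5-dimethoxyphenyl]-6-[4-(benzyloxy)-3-methoxyphenyl]-3,7-dioxabicyclo[3.3.0]octan-8-one, via lithium carboxylate 14 (not isolated)
Conditions: LiCl, H2O, DMSO, 140 °C
Reagents that add atoms: none
Why: Krapcho demethoxycarbonylation: chloride dealkylates the methyl ester, carboxylate 14 (β to the lactone carbonyl) loses CO2 and the lactone enolate is protonated by water. Protonation can only give the cis-fused bicycle, so the former C3 is set with the lactone carbonyl cis to the C4 side chain and trans to the C2 aryl group. That aryl group already sits on the convex face, so a reversible ring opening of the enolate would return the same isomer.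

Step 8
Reactants: 15 (1S,2S,5R,6RS)-2-[4-(benzyloxy)-3,5-dimethoxyphenyl]-6-[4-(benzyloxy)-3-methoxyphenyl]-3,7-dioxabicyclo[3.3.0]octan-8-one
Product: 17 (2S,3S,4R)-2-(4-hydroxy-3,5-dimethoxyphenyl)-4-[(4-hydroxy-3-methoxyphenyl)methyl]oxolane-3-carboxylic acid, via bisphenol lactone 16 (not isolated)
Conditions: H2 (1 atm), Pd/C (10 %), EtOAc–EtOH, rt, stopped after uptake of 3 equiv
Reagents that add atoms: none
Why: Catalytic hydrogenolysis removes the two O-benzyl groups first (16) and then the benzylic lactone C–O bond, which has a carboxylate as leaving group and a para-hydroxyaryl group; both C6 epimers converge on the CH2 group. The C2–O1 ether would have to release an alkoxide and should be cleaved more slowly under neutral conditions, which is why no acid is added and the uptake is watched; C2, C3 and C4 are not touched.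

Step 9
Reactants: 17 (2S,3S,4R)-2-(4-hydroxy-3,5-dimethoxyphenyl)-4-[(4-hydroxy-3-methoxyphenyl)methyl]oxolane-3-carboxylic acid
Product: 18 4-[(2S,3R,4R)-3-(hydroxymethyl)-4-[(4-hydroxy-3-methoxyphenyl)methyl]oxolan-2-yl]-2,6-dimethoxyphenol (5-methoxylariciresinol)
Conditions: BH3·THF (5 equiv), THF, 0 °C to rt; then MeOH
Reagents that add atoms: none
Why: Borane reduces the carboxylic acid through its acyloxyborane and leaves the ether and the arenes alone; the phenols only consume hydride as aryloxyboranes, which the methanol quench cleaves. No stereocentre is affected (the descriptor of C3 changes from S to R only because the substituent priorities change).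

Step 10
Reactants: 18 4-[(2S,3R,4R)-3-(hydroxymethyl)-4-[(4-hydroxy-3-methoxyphenyl)methyl]oxolan-2-yl]-2,6-dimethoxyphenol; 19 (E)-ferulic acid
Product: 20 [(2S,3R,4R)-2-(4-hydroxy-3,5-dimethoxyphenyl)-4-[(4-hydroxy-3-methoxyphenyl)methyl]oxolan-3-yl]methyl (2E)-3-(4-hydroxy-3-methoxyphenyl)prop-2-enoate
Conditions: PPh3, DIAD, THF, 0 °C to rt
Reagents that add atoms: none
Why: Mitsunobu esterification: the betaine from PPh3 and DIAD is protonated by the carboxylic acid, the strongest acid present, and the ferulate anion displaces the alkoxyphosphonium group at the primary carbon, so no stereocentre is involved. Phenols are much weaker acids and poorer nucleophiles here, and chemoselective esterification of phenolic acids with phenol-bearing primary alcohols under these conditions is known; the E alkene is unchanged.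

## Compound list

1 | syringaldehyde (4-hydroxy-3,5-dimethoxybenzaldehyde) | COc1cc(C=O)cc(OC)c1O | starting material
2 | 4-(benzyloxy)-3,5-dimethoxybenzaldehyde | COc1cc(C=O)cc(OC)c1OCc1ccccc1 | intermediate
3 | dimethyl malonate | COC(=O)CC(=O)OC | starting material
4 | dimethyl 2-{[4-(benzyloxy)-3,5-dimethoxyphenyl]methylidene}propanedioate | COC(=O)C(=Cc1cc(OC)c(OCc2ccccc2)c(OC)c1)C(=O)OC | intermediate
5 | racemic 2-ethenyloxirane | C=CC1CO1 | starting material
6 | dimethyl (2R,4R)-2-[4-(benzyloxy)-3,5-dimethoxyphenyl]-4-ethenyloxolane-3,3-dicarboxylate | COC(=O)C1(C(=O)OC)[C@@H](C=C)CO[C@@H]1c1cc(OC)c(OCc2ccccc2)c(OC)c1 | intermediate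
7 | dimethyl (2R,4R)-2-[4-(benzyloxy)-3,5-dimethoxyphenyl]-4-(1,2,4-trioxolan-3-yl)oxolane-3,3-dicarboxylate (ozonide, trioxolane carbon undefined) | COC(=O)C1(C(=O)OC)[C@@H](C2OOCO2)CO[C@@H]1c1cc(OC)c(OCc2ccccc2)c(OC)c1 | intermediate (not isolated)
8 | dimethyl (2R,4R)-2-[4-(benzyloxy)-3,5-dimethoxyphenyl]-4-formyloxolane-3,3-dicarboxylate | COC(=O)C1(C(=O)OC)[C@@H](C=O)CO[C@@H]1c1cc(OC)c(OCc2ccccc2)c(OC)c1 | intermediate
9 | 4-bromo-2-methoxyphenol | COc1cc(Br)ccc1O | starting material
10 | 1-(benzyloxy)-4-bromo-2-methoxybenzene | COc1cc(Br)ccc1OCc1ccccc1 | intermediate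
11 | [4-(benzyloxy)-3-methoxyphenyl]magnesium bromide | COc1cc([Mg]Br)ccc1OCc1ccccc1 | intermediate (not isolated)
12 | bromomagnesium alkoxide of dimethyl (2R,4R)-2-[4-(benzyloxy)-3,5-dimethoxyphenyl]-4-{[4-(benzyloxy)-3-methoxyphenyl](hydroxy)methyl}oxolane-3,3-dicarboxylate (carbinol epimers) | COC(=O)C1(C(=O)OC)[C@@H](C(O[Mg]Br)c2ccc(OCc3ccccc3)c(OC)c2)CO[C@@H]1c1cc(OC)c(OCc2ccccc2)c(OC)c1 | intermediate (not isolated)
13 | methyl (1S,2R,5R,6RS)-2-[4-(benzyloxy)-3,5-dimethoxyphenyl]-6-[4-(benzyloxy)-3-methoxyphenyl]-8-oxo-3,7-dioxabicyclo[3.3.0]octane-1-carboxylate (C6 epimers) | COC(=O)[C@@]12[C@@H](c3cc(OC)c(OCc4ccccc4)c(OC)c3)OC[C@@H]1C(c1ccc(OCc3ccccc3)c(OC)c1)OC2=O | intermediate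
14 | lithium (1S,2R,5R,6RS)-2-[4-(benzyloxy)-3,5-dimethoxyphenyl]-6-[4-(benzyloxy)-3-methoxyphenyl]-8-oxo-3,7-dioxabicyclo[3.3.0]octane-1-carboxylate | [Li+].[O-]C(=O)[C@@]12[C@@H](c3cc(OC)c(OCc4ccccc4)c(OC)c3)OC[C@@H]1C(c1ccc(OCc3ccccc3)c(OC)c1)OC2=O | intermediate (not isolated)
15 | (1S,2S,5R,6RS)-2-[4-(benzyloxy)-3,5-dimethoxyphenyl]-6-[4-(benzyloxy)-3-methoxyphenyl]-3,7-dioxabicyclo[3.3.0]octan-8-one (cis-fused, 2-aryl on the convex face, C6 epimers) | O=C1OC(c2ccc(OCc3ccccc3)c(OC)c2)[C@H]2CO[C@H](c3cc(OC)c(OCc4ccccc4)c(OC)c3)[C@@H]12 | intermediate
16 | (1S,2S,5R,6RS)-2-(4-hydroxy-3,5-dimethoxyphenyl)-6-(4-hydroxy-3-methoxyphenyl)-3,7-dioxabicyclo[3.3.0]octan-8-one | O=C1OC(c2ccc(O)c(OC)c2)[C@H]2CO[C@H](c3cc(OC)c(O)c(OC)c3)[C@@H]12 | intermediate (not isolated)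
17 | (2S,3S,4R)-2-(4-hydroxy-3,5-dimethoxyphenyl)-4-[(4-hydroxy-3-methoxyphenyl)methyl]oxolane-3-carboxylic acid | OC(=O)[C@H]1[C@@H](Cc2ccc(O)c(OC)c2)CO[C@@H]1c1cc(OC)c(O)c(OC)c1 | intermediate
18 | 4-[(2S,3R,4R)-3-(hydroxymethyl)-4-[(4-hydroxy-3-methoxyphenyl)methyl]oxolan-2-yl]-2,6-dimethoxyphenol (5-methoxylariciresinol) | OC[C@H]1[C@@H](Cc2ccc(O)c(OC)c2)CO[C@@H]1c1cc(OC)c(O)c(OC)c1 | intermediate
19 | (E)-ferulic acid | COc1cc(/C=C/C(=O)O)ccc1O | starting material
20 | [(2S,3R,4R)-2-(4-hydroxy-3,5-dimethoxyphenyl)-4-[(4-hydroxy-3-methoxyphenyl)methyl]oxolan-3-yl]methyl (2E)-3-(4-hydroxy-3-methoxyphenyl)prop-2-enoate | COc1cc(/C=C/C(=O)OC[C@H]2[C@@H](Cc3ccc(O)c(OC)c3)CO[C@@H]2c2cc(OC)c(O)c(OC)c2)ccc1O | target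

## Step count and least certain steps

Total: 10 steps. Longest linear sequence: 9 steps (1 → 2 → 4 → 6 → 8 → 13 → 15 → 17 → 18 → 20, steps 1–4 and 6–10); the branch 9 → 10 is one step.

**Step 3 (key step).**
- Risk: the oxa-Michael addition may be too slow. The trialkoxyaryl group makes 4 a weak acceptor, so the palladium zwitterion may be lost to β-hydride elimination or to oligomerisation of the epoxide before it is trapped. The 2,4-trans preference and the enantiomeric purity may also be incomplete, because both are decided in a ring closure that has been demonstrated with stronger acceptors.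
- Fallback: it sets out from 2, which is condensed with Meldrum's acid (2,2-dimethyl-1,3-dioxane-4,6-dione; water, 75 °C) to the arylidene Meldrum's acid F1, an acceptor that is many orders of magnitude more electrophilic. F1 is taken through the same palladium cycloaddition with 5 to the spiro adduct F2. NaOMe in MeOH opens the dioxanedione with loss of acetone to the sodium half-ester F3 (both C3 epimers, which converge), and MeI in DMF returns the route to 6.
- A minor share of the C2 epimer would be removed by chromatography at 6 or at the crystalline lactone 15.

**Step 6.**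
- Risk: the basic Grignard reagent may enolise the α-branched, β-alkoxy aldehyde. This would erode the configuration at C4 or open the ring by β-elimination. The epimer with the aryl group on the concave face may also lactonise slowly.
- Fallback: it sets out from 8 and 10. Bromide 10 is converted (n-BuLi, THF, −78 °C; B(OiPr)3; aqueous HCl) into [4-(benzyloxy)-3-methoxyphenyl]boronic acid F4. F4 is added to 8 under near-neutral rhodium catalysis (Rh(acac)(CO)2, P(t-Bu)3, DME–H2O, 50 °C) to give the hydroxy diester F5. Catalytic PPTS in toluene at 60 °C closes F5 to 13.

**Step 7.**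
- Risk: at 140 °C the lactone enolate released by decarboxylation may expel O3 (opening of the tetrahydrofuran by β-elimination), or chloride may open the benzylic lactone, before protonation occurs.
- Fallback: it sets out from 13. LiOH in aqueous THF hydrolyses the ester (and opens the lactone), and acidification with cold HCl closes the lactone again with the only carboxyl group that can reach, giving the lactone acid F6. F6 is decarboxylated in toluene at 90 °C through the neutral enol, which has no tendency to eliminate, and the route is rejoined at 15.

**Step 8.**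
- Risk: over-reduction. Once the phenols are free, the C2–O1 bond is a para-hydroxybenzylic ether and may be hydrogenolysed in competition with the lactone C–O bond, which would open the tetrahydrofuran.
- Fallback: it sets out from 15. The hydrogenolysis is stopped after the fast cleavage of the two benzyl ethers, and 16 is isolated. 16 is treated with DBU and NaBH4 in THF–i-PrOH at rt: the guaiacyl phenoxide expels the carboxylate to give the quinone methide acid F7, which borohydride reduces at the exocyclic carbon, and acidification gives 17. The ether at C2 would have to expel an alkoxide and should not react.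

**Step 10.**
- Risk: loss of chemoselectivity. Phenols may be alkylated by the alkoxyphosphonium ion, or substitution at the β-branched primary carbon may be slow enough for side reactions of ferulic acid to intervene.
- Fallback: it sets out from 18. Ac2O in aqueous NaOH at 0 °C (Schotten–Baumann conditions) acetylates only the phenoxides and gives the diacetate F8. Steglich esterification (EDC·HCl, DMAP, CH2Cl2) with 4-O-acetylferulic acid F9 (from 19 by the same acetylation) gives the triacetate F10. Pyrrolidine in CH2Cl2 at 0 °C removes the three aryl acetates much faster than it attacks the alkyl cinnamate and gives 20.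

## Further compounds

F1 | step 3 | 5-{[4-(benzyloxy)-3,5-dimethoxyphenyl]methylidene}-2,2-dimethyl-1,3-dioxane-4,6-dione | CC1(C)OC(=O)C(=Cc2cc(OC)c(OCc3ccccc3)c(OC)c2)C(=O)O1
F2 | step 3 | (1R,4R)-1-[4-(benzyloxy)-3,5-dimethoxyphenyl]-4-ethenyl-8,8-dimethyl-2,7,9-trioxaspiro[4.5]decane-6,10-dione | CC1(C)OC(=O)C2(C(=O)O1)[C@@H](C=C)CO[C@@H]2c1cc(OC)c(OCc2ccccc2)c(OC)c1
F3 | step 3 | sodium (2R,4R)-2-[4-(benzyloxy)-3,5-dimethoxyphenyl]-4-ethenyl-3-(methoxycarbonyl)oxolane-3-carboxylate (C3 epimers) | [Na+].[O-]C(=O)C1(C(=O)OC)[C@@H](C=C)CO[C@@H]1c1cc(OC)c(OCc2ccccc2)c(OC)c1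
F4 | step 6 | [4-(benzyloxy)-3-methoxyphenyl]boronic acid | COc1cc(B(O)O)ccc1OCc1ccccc1
F5 | step 6 | dimethyl (2R,4R)-2-[4-(benzyloxy)-3,5-dimethoxyphenyl]-4-{[4-(benzyloxy)-3-methoxyphenyl](hydroxy)methyl}oxolane-3,3-dicarboxylate (carbinol epimers) | COC(=O)C1(C(=O)OC)[C@@H](C(O)c2ccc(OCc3ccccc3)c(OC)c2)CO[C@@H]1c1cc(OC)c(OCc2ccccc2)c(OC)c1
F6 | step 7 | (1S,2R,5R,6RS)-2-[4-(benzyloxy)-3,5-dimethoxyphenyl]-6-[4-(benzyloxy)-3-methoxyphenyl]-8-oxo-3,7-dioxabicyclo[3.3.0]octane-1-carboxylic acid | OC(=O)[C@@]12[C@@H](c3cc(OC)c(OCc4ccccc4)c(OC)c3)OC[C@@H]1C(c1ccc(OCc3ccccc3)c(OC)c1)OC2=O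
F7 | step 8 | (2S,3S,4R)-2-(4-hydroxy-3,5-dimethoxyphenyl)-4-[(3-methoxy-4-oxocyclohexa-2,5-dien-1-ylidene)methyl]oxolane-3-carboxylic acid (quinone methide, formed as its salt, alkene geometry undefined) | OC(=O)[C@H]1[C@@H](C=C2C=CC(=O)C(OC)=C2)CO[C@@H]1c1cc(OC)c(O)c(OC)c1
F8 | step 10 | 4-[(2S,3R,4R)-4-{[4-(acetyloxy)-3-methoxyphenyl]methyl}-3-(hydroxymethyl)oxolan-2-yl]-2,6-dimethoxyphenyl acetate | OC[C@H]1[C@@H](Cc2ccc(OC(C)=O)c(OC)c2)CO[C@@H]1c1cc(OC)c(OC(C)=O)c(OC)c1
F9 | step 10 | (2E)-3-[4-(acetyloxy)-3-methoxyphenyl]prop-2-enoic acid | COc1cc(/C=C/C(=O)O)ccc1OC(C)=O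
F10 | step 10 | tri-O-acetyl derivative of 20 | COc1cc(/C=C/C(=O)OC[C@H]2[C@@H](Cc3ccc(OC(C)=O)c(OC)c3)CO[C@@H]2c2cc(OC)c(OC(C)=O)c(OC)c2)ccc1OC(C)=O
A1 | alternative 1 | trans-2-syringyl-3-(triethylsilyloxymethyl)-4-(guaiacylmethyl)-2,3-dihydrofuran, phenols as tert-butyldimethylsilyl ethers | CC[Si](CC)(CC)OC[C@H]1C(Cc2ccc(O[Si](C)(C)C(C)(C)C)c(OC)c2)=CO[C@@H]1c1cc(OC)c(O[Si](C)(C)C(C)(C)C)c(OC)c1
A2 | alternative 1 | 1-formyl-1-(guaiacylmethyl)-2-syringyl-3-(triethylsilyloxymethyl)cyclopropane, phenols as tert-butyldimethylsilyl ethers (only the silyloxymethyl-bearing carbon is defined; the other two are lost in the ring expansion) | O=CC1(Cc2ccc(O[Si](C)(C)C(C)(C)C)c(OC)c2)C(c2cc(OC)c(O[Si](C)(C)C(C)(C)C)c(OC)c2)[C@H]1CO[Si](CC)(CC)CC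
A3 | alternative 2 | 2-syringyl-6-guaiacyl-3,7-dioxabicyclo[3.3.0]octan-8-one, benzyl-protected, cis-fused, 6-aryl on the convex face, C2 epimers | O=C1[C@H]2[C@@H]([C@H](O1)c3ccc(OCc4ccccc4)c(OC)c3)COC2c5cc(OC)c(OCc6ccccc6)c(OC)c5
A4 | alternative 2 | trans-4-[(syringylmethoxy)methyl]-5-guaiacyl-3-diazooxolan-2-one, benzyl-protected | O=C1O[C@H](c2ccc(OCc3ccccc3)c(OC)c2)[C@@H](COCc2cc(OC)c(OCc3ccccc3)c(OC)c2)C1=[N+]=[N-]
A5 | alternative 3 | 5-methoxylariciresinol bis(tert-butyldimethylsilyl) ether | OC[C@H]1[C@@H](Cc2ccc(O[Si](C)(C)C(C)(C)C)c(OC)c2)CO[C@@H]1c1cc(OC)c(O[Si](C)(C)C(C)(C)C)c(OC)c1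
A6 | alternative 3 | (E)-cinnamyl ether of syringyl(oxiran-2-yl)methanol, phenols as tert-butyldimethylsilyl ethers (oxirane carbon undefined; it becomes the radical centre) | C1OC1[C@H](OC/C=C/c1ccc(O[Si](C)(C)C(C)(C)C)c(OC)c1)c1cc(OC)c(O[Si](C)(C)C(C)(C)C)c(OC)c1
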